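**Retrosynthetic overview**
1. The carbocycle is built first, in the only C–C bond-forming step: Diels–Alder reaction of furan 1 with ethyl propiolate 2 gives the oxygen-bridged diene 3; reduction to 4 and esterification with benzoic acid 5 give 6.
2. Key disconnection (C–O): acetic acid 7 opens the oxygen bridge of 6 in an enantioselective anti SN2' ring opening to the trans hydroxy acetate 8, which sets both carbinol centres and the absolute configuration.
3. Deacetylation gives diol 9; both oxirane rings are then closed in one hydroxyl-directed operation (through 10) to the anti bis-epoxide 11.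
4. Acetylation with acetic anhydride 12 gives 13; the last C–O bond comes from regioselective anti hydrolysis of the disubstituted oxirane, giving target 14.
5. Ring order: carbocycle with oxygen bridge, bridge opened, two oxiranes closed, one oxirane opened.

Assumption: the sense of induction in step 4 is taken by analogy with the benzo-fused parent reaction (the (S,R)-ligand is expected to give the (S,S)-hydroxy ester); if it proves opposite, the enantiomeric ligand is used.

Convention: in steps 6 to 8 ring positions carry the target locants (C1 bears CH2OBz and is an oxirane carbon, C2 and C3 bear the acetates, C4 and C5 the hydroxyls, C6 is the oxirane CH); in the diene names the same carbons are C1, C6, C5, C4, C3, C2.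

**Route**

Step 1
Reactants: 1 furan; 2 ethyl propiolate
Product: 3 rac-ethyl 7-oxabicyclo[2.2.1]hepta-2,5-diene-2-carboxylate
Conditions: AlCl3 (1.0 equiv), furan (5 equiv), CH2Cl2, −20 to 0 °C, 30 min; cold aq. NaHCO3
Reagents that add atoms: none
Why: Lewis-acid-accelerated Diels–Alder reaction of furan with the propiolate; low temperature and short time keep the acid-labile 1:1 adduct from isomerising to a phenol, and both bridgehead centres form together (racemate, resolved in step 4).

Step 2
Reactants: 3 rac-ethyl 7-oxabicyclo[2.2.1]hepta-2,5-diene-2-carboxylate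
Product: 4 rac-(7-oxabicyclo[2.2.1]hepta-2,5-dien-2-yl)methanol
Conditions: i-Bu2AlH (2.2 equiv), CH2Cl2, −78 °C; aq. KNaC4H4O6 (potassium sodium tartrate)
Reagents that add atoms: none
Why: 1,2-reduction of the conjugated ester to the allylic alcohol by the aluminium hydride at −78 °C leaves both strained alkenes and the oxygen bridge intact, and the neutral tartrate work-up avoids acid-catalysed aromatisation.

Step 3
Reactants: 4 rac-(7-oxabicyclo[2.2.1]hepta-2,5-dien-2-yl)methanol; 5 benzoic acid
Product: 6 rac-(7-oxabicyclo[2.2.1]hepta-2,5-dien-2-yl)methyl benzoate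
Conditions: DCC (1.1 equiv), DMAP (0.1 equiv), CH2Cl2, 0 °C to rt
Reagents that add atoms: none
Why: Steglich esterification acylates the primary alcohol under neutral conditions that the acid-sensitive oxanorbornadiene tolerates; no stereocentre is touched.

Step 4
Reactants: 6 rac-(7-oxabicyclo[2.2.1]hepta-2,5-dien-2-yl)methyl benzoate; 7 acetic acid
Product: 8 [(5S,6S)-5-acetoxy-6-hydroxycyclohexa-1,3-dien-1-yl]methyl benzoate
Conditions: [Rh(cod)Cl]2 (2.5 mol%), (S)-1-[(R)-2-(diphenylphosphino)ferrocenyl]ethyldi-tert-butylphosphine (6 mol%), AcOH (3 equiv), Et3N (3 equiv), THF, 50 °C; chromatography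
Reagents that add atoms: none
Why: Proposed new method: monovalent rhodium on the bulky, electron-rich ferrocenyl diphosphine binds the unsubstituted alkene and the bridging oxygen on the exo face and inserts into one doubly allylic bridgehead C–O bond; the chiral catalyst selects the bridgehead of one absolute topicity, which in (1R,4S)-6 is C4 (remote from the substituted alkene carbon, also favoured sterically and by the alkyl-stabilised dienyl terminus), and acetate attacks the rhodium allyl at C6 anti to the metal (SN2' overall), giving the trans hydroxy acetate with the new C–OAc centre S and the retained carbinol S; the (1S,4R)-enantiomer is opened at its other bridgehead to a separable regioisomer (regiodivergent parallel kinetic resolution, at most 50% of 8); the closest known reaction is the rhodium/ferrocenyl-diphosphine-catalysed asymmetric ring opening of meso oxabenzonorbornadienes with carboxylic acids and its regiodivergent variant on unsymmetrical benzo-fused oxabicycles, here extended to a non-benzo-fused, C2-substituted 7-oxanorbornadiene, which to my knowledge has not been shown.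

Step 5
Reactants: 8 [(5S,6S)-5-acetoxy-6-hydroxycyclohexa-1,3-dien-1-yl]methyl benzoate
Product: 9 [(5S,6S)-5,6-dihydroxycyclohexa-1,3-dien-1-yl]methyl benzoate
Conditions: K2CO3 (0.2 equiv), MeOH, −10 to 0 °C; AcOH quench at full conversion of 8
Reagents that add atoms: none
Why: carbonate-catalysed transesterification (Zemplén-type methanolysis) removes the secondary acetate, activated by the neighbouring hydroxyl, far faster than the primary benzoate; both stereocentres are untouched and the free trans-diol is needed to direct step 6.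

Step 6
Reactants: 9 [(5S,6S)-5,6-dihydroxycyclohexa-1,3-dien-1-yl]methyl benzoate
Product: 11 [(1R,2S,4R,5R,6R,7R)-5,6-dihydroxy-3,8-dioxatricyclo[5.1.0.0^{2,4}]octan-4-yl]methyl benzoate, via monoepoxide diol 10 (not isolated)
Conditions: VO(acac)2 (5 mol%), t-BuOOH (2.5 equiv, in decane), CH2Cl2, 0 °C to rt
Reagents that add atoms: tert-butyl hydroperoxide, CC(C)(C)OO
Why: vanadium-catalysed hydroxyl-directed (Sharpless-type) epoxidation: each allylic alkoxide–vanadium–peroxide delivers oxygen to its own neighbouring alkene on the face of that hydroxyl, so the C1–C6 oxirane forms cis to the C2 hydroxyl and the C4–C5 oxirane cis to the C3 hydroxyl (and anti to the first oxirane), setting four stereocentres.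

Step 7
Reactants: 11 [(1R,2S,4R,5R,6R,7R)-5,6-dihydroxy-3,8-dioxatricyclo[5.1.0.0^{2,4}]octan-4-yl]methyl benzoate; 12 acetic anhydride
Product: 13 [(1R,2S,4S,5R,6S,7S)-5,6-diacetoxy-3,8-dioxatricyclo[5.1.0.0^{2,4}]octan-4-yl]methyl benzoate
Conditions: Ac2O (3 equiv), pyridine, DMAP (5 mol%), CH2Cl2, 0 °C
Reagents that add atoms: none
Why: standard DMAP-catalysed acetylation of the two secondary alcohols; each hydroxyl is cis to its neighbouring oxirane, so no Payne rearrangement is possible and both epoxides survive.

Step 8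
Reactants: 13 [(1R,2S,4S,5R,6S,7S)-5,6-diacetoxy-3,8-dioxatricyclo[5.1.0.0^{2,4}]octan-4-yl]methyl benzoate
Product: 14 [(1S,2R,3S,4R,5R,6S)-2,3-diacetoxy-4,5-dihydroxy-7-oxabicyclo[4.1.0]heptan-1-yl]methyl benzoate (target)
Conditions: HClO4 (5 mol%), THF–H2O (3:1), 0 °C to rt
Reagents that add atoms: water, O
Why: acid-catalysed anti (SN2-type) epoxide hydrolysis at C4, the carbon not flanked by the other oxirane: C5 is shielded on the attack face by the neighbouring epoxide oxygen and inductively deactivated, the cis C3 acetate cannot participate, and 1,3-participation by the C2 acetate would deliver oxygen to the same carbon and face, so inversion at C4 with retention at C5 gives the 4,5-trans-diol while the trisubstituted oxirane, flanked by two acyloxy-bearing carbons, reacts more slowly.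

**Compound list**
1 | furan | c1ccoc1 | starting material
2 | ethyl propiolate | CCOC(=O)C#C | starting material
3 | rac-ethyl 7-oxabicyclo[2.2.1]hepta-2,5-diene-2-carboxylate (racemate; (1R,4S)-enantiomer drawn) | CCOC(=O)C1=C[C@@H]2C=C[C@H]1O2 | intermediate
4 | rac-(7-oxabicyclo[2.2.1]hepta-2,5-dien-2-yl)methanol (racemate; (1R,4S)-enantiomer drawn) | OCC1=C[C@@H]2C=C[C@H]1O2 | intermediate
5 | benzoic acid | OC(=O)c1ccccc1 | starting material
6 | rac-(7-oxabicyclo[2.2.1]hepta-2,5-dien-2-yl)methyl benzoate (racemate; (1R,4S)-enantiomer drawn, the one that gives 8) | O=C(OCC1=C[C@@H]2C=C[C@H]1O2)c1ccccc1 | intermediate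
7 | acetic acid | CC(=O)O | starting material
8 | [(5S,6S)-5-acetoxy-6-hydroxycyclohexa-1,3-dien-1-yl]methyl benzoate | O=C(OCC1=CC=C[C@H](OC(C)=O)[C@H]1O)c1ccccc1 | intermediate
9 | [(5S,6S)-5,6-dihydroxycyclohexa-1,3-dien-1-yl]methyl benzoate | O=C(OCC1=CC=C[C@H](O)[C@H]1O)c1ccccc1 | intermediate
10 | [(1R,2R,3S,6S)-2,3-dihydroxy-7-oxabicyclo[4.1.0]hept-4-en-1-yl]methyl benzoate (oxirane cis to the 2-hydroxyl) | O[C@H]1C=C[C@@H]2O[C@]2(COC(=O)c2ccccc2)[C@@H]1O | intermediate
11 | [(1R,2S,4R,5R,6R,7R)-5,6-dihydroxy-3,8-dioxatricyclo[5.1.0.0^{2,4}]octan-4-yl]methyl benzoate (oxiranes anti to each other, each cis to its neighbouring hydroxyl) | O[C@H]1[C@H]2O[C@H]2[C@@H]2O[C@]2(COC(=O)c2ccccc2)[C@@H]1O | intermediate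
12 | acetic anhydride | CC(=O)OC(C)=O | starting material
13 | [(1R,2S,4S,5R,6S,7S)-5,6-diacetoxy-3,8-dioxatricyclo[5.1.0.0^{2,4}]octan-4-yl]methyl benzoate | CC(=O)O[C@H]1[C@H]2O[C@H]2[C@@H]2O[C@]2(COC(=O)c2ccccc2)[C@@H]1OC(C)=O | intermediate
14 | [(1S,2R,3S,4R,5R,6S)-2,3-diacetoxy-4,5-dihydroxy-7-oxabicyclo[4.1.0]heptan-1-yl]methyl benzoate | CC(=O)O[C@H]1[C@H](O)[C@@H](O)[C@@H]2O[C@]2(COC(=O)c2ccccc2)[C@@H]1OC(C)=O | target

**Totals**
Total step count: 8. Longest linear sequence: 8 steps (from furan 1).

**Three steps most likely to fail, with fallbacks**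

Step 4 (the proposed new ring opening). Risks: rhodium-induced isomerisation of the non-benzo oxanorbornadiene to a phenol, loss of water from 8 to an arene, weak catalyst control of which bridgehead opens, and a ceiling of 50%. The fallback uses known chemistry; it sets out from benzoic acid 5 and comes back at diol 9. Birch reduction of 5 (Na, liquid NH3, EtOH) gives cyclohexa-2,5-diene-1-carboxylic acid F1. LiAlH4 reduces it to cyclohexa-2,5-dien-1-ylmethanol F2, and DCC/DMAP esterification with more 5 gives cyclohexa-2,5-dien-1-ylmethyl benzoate F3. One equivalent of buffered mCPBA gives the racemic mono-epoxide (7-oxabicyclo[4.1.0]hept-3-en-2-yl)methyl benzoate F4. Ring opening with Ac2O and catalytic n-Bu4NOAc gives the racemic trans-diacetate (5,6-diacetoxycyclohex-2-en-1-yl)methyl benzoate F5; either regiochemistry of opening leads to the same diacetate series once the side-chain carbon becomes sp2. Br2 adds to the remaining alkene to give (2,3-dibromo-5,6-diacetoxycyclohexyl)methyl benzoate F6, and double dehydrobromination with DBU gives the racemic diene rac-(5,6-trans-diacetoxycyclohexa-1,3-dien-1-yl)methyl benzoate F7. Lipase-catalysed hydrolysis (Burkholderia cepacia lipase, pH 7 buffer/MTBE) is expected by the Kazlauskas rule to consume the (5R,6R)-enantiomer, leaving [(5S,6S)-5,6-diacetoxycyclohexa-1,3-dien-1-yl]methyl benzoate F8. Methanolysis of F8 under the conditions of step 5 gives 9.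

Step 6 (double directed epoxidation of a dehydration-prone dihydrodiol). Risks: aromatisation of 9, vanadium-mediated oxidation of the allylic alcohols, and loss of the intermediate vinyl oxirane 10. The fallback makes the oxiranes one at a time with the diol never free; it sets out from hydroxy acetate 8 and comes back at 13. VO(acac)2 with 1.1 equiv t-BuOOH epoxidises only the alkene allylic to the free hydroxyl, giving [(1R,2R,3S,6S)-3-acetoxy-2-hydroxy-7-oxabicyclo[4.1.0]hept-4-en-1-yl]methyl benzoate F9. Ac2O/pyridine gives the diacetate [(1S,2R,3S,6S)-2,3-diacetoxy-7-oxabicyclo[4.1.0]hept-4-en-1-yl]methyl benzoate F10. Buffered mCPBA then epoxidises the remaining alkene under substrate control, anti to the existing oxirane, to give 13.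

Step 8 (regioselective hydrolysis). Risks: water may attack C5 instead of C4, giving the 4,5-bis-epimeric diol; the C1–C6 oxirane may open; acetyl groups may migrate. The fallback uses the complementary bis-epoxide, in which attack at C5 gives 14; it sets out from hydroxy acetate 8 and comes back at 14. Photooxygenation of 8 (O2, tetraphenylporphyrin sensitiser, visible light, CH2Cl2, −20 °C) gives, by the hydroxyl-directed [4+2] addition of singlet oxygen, the endoperoxide (8-acetoxy-7-hydroxy-2,3-dioxabicyclo[2.2.2]oct-5-en-1-yl)methyl benzoate F11, with the peroxide bridge cis to the hydroxyl and trans to the acetate. Co(TPP) (cobalt 5,10,15,20-tetraphenylporphyrinate, catalytic, CH2Cl2, 0 °C) rearranges it to the syn bis-epoxide [(1S,2S,4R,5R,6R,7R)-6-acetoxy-5-hydroxy-3,8-dioxatricyclo[5.1.0.0^{2,4}]octan-4-yl]methyl benzoate F12. Acetylation gives [(1S,2S,4S,5R,6S,7R)-5,6-diacetoxy-3,8-dioxatricyclo[5.1.0.0^{2,4}]octan-4-yl]methyl benzoate F13. Its hydrolysis at C5 (anti, from the face opposite both oxiranes, under neutral or weakly acidic aqueous conditions to limit acetate participation at C4) gives 14.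

**Further compounds**
F1 | step 4 | cyclohexa-2,5-diene-1-carboxylic acid | OC(=O)C1C=CCC=C1
F2 | step 4 | cyclohexa-2,5-dien-1-ylmethanol | OCC1C=CCC=C1
F3 | step 4 | cyclohexa-2,5-dien-1-ylmethyl benzoate | O=C(OCC1C=CCC=C1)c1ccccc1
F4 | step 4 | rac-(7-oxabicyclo[4.1.0]hept-3-en-2-yl)methyl benzoate, oxirane anti to the side chain (racemate, one enantiomer drawn) | O=C(OC[C@@H]1C=CC[C@H]2O[C@@H]12)c1ccccc1
F5 | step 4 | rac-(5,6-trans-diacetoxycyclohex-2-en-1-yl)methyl benzoate (racemate, one enantiomer drawn) | O=C(OC[C@@H]1C=CC[C@H](OC(C)=O)[C@H]1OC(C)=O)c1ccccc1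
F6 | step 4 | rac-(2,3-dibromo-5,6-trans-diacetoxycyclohexyl)methyl benzoate (trans-dibromide, bromine-bearing centres not assigned) | O=C(OC[C@@H]1C(Br)C(Br)C[C@H](OC(C)=O)[C@H]1OC(C)=O)c1ccccc1
F7 | step 4 | rac-(5,6-trans-diacetoxycyclohexa-1,3-dien-1-yl)methyl benzoate (racemate, (5S,6S)-enantiomer drawn) | O=C(OCC1=CC=C[C@H](OC(C)=O)[C@H]1OC(C)=O)c1ccccc1
F8 | step 4 | [(5S,6S)-5,6-diacetoxycyclohexa-1,3-dien-1-yl]methyl benzoate | O=C(OCC1=CC=C[C@H](OC(C)=O)[C@H]1OC(C)=O)c1ccccc1
F9 | step 6 | [(1R,2R,3S,6S)-3-acetoxy-2-hydroxy-7-oxabicyclo[4.1.0]hept-4-en-1-yl]methyl benzoate | CC(=O)O[C@H]1C=C[C@@H]2O[C@]2(COC(=O)c2ccccc2)[C@@H]1O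
F10 | step 6 | [(1S,2R,3S,6S)-2,3-diacetoxy-7-oxabicyclo[4.1.0]hept-4-en-1-yl]methyl benzoate | CC(=O)O[C@H]1C=C[C@@H]2O[C@]2(COC(=O)c2ccccc2)[C@@H]1OC(C)=O
F11 | step 8 | (8-acetoxy-7-hydroxy-2,3-dioxabicyclo[2.2.2]oct-5-en-1-yl)methyl benzoate, peroxide bridge cis to the 7-hydroxyl and trans to the 8-acetoxy group | O=C(OC[C@]12OO[C@H](C=C1)[C@H](OC(C)=O)[C@H]2O)c1ccccc1
F12 | step 8 | [(1S,2S,4R,5R,6R,7R)-6-acetoxy-5-hydroxy-3,8-dioxatricyclo[5.1.0.0^{2,4}]octan-4-yl]methyl benzoate | CC(=O)O[C@H]1[C@@H]2O[C@@H]2[C@@H]2O[C@]2(COC(=O)c2ccccc2)[C@@H]1O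
F13 | step 8 | [(1S,2S,4S,5R,6S,7R)-5,6-diacetoxy-3,8-dioxatricyclo[5.1.0.0^{2,4}]octan-4-yl]methyl benzoate | CC(=O)O[C@H]1[C@@H]2O[C@@H]2[C@@H]2O[C@]2(COC(=O)c2ccccc2)[C@@H]1OC(C)=O
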